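**Plan**
- Retrosynthesis: the side-chain alkenes C9=C10 (Julia–Kocienski) and C7=C8 (Wittig) are cut first, then the ring bonds C4–C5 and O2–C3 (ring numbered O1–O2–C3–C4–C5), and finally the peroxyketal goes back to a 2-methylalk-1-ene.
- Enabling feature: C5 (CH3, chain, O1) sits at the oxidation level of a methyl-ketone carbonyl and can be a peroxycarbenium carbon; C4–C3 with its CH3 and CH2CO2R arm is the CH2=C(CH3) unit of a 3-methylbut-3-enoate. The dioxolane is therefore the sum of a ketone-derived peroxide cation and a 1,1-disubstituted alkene.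
- Forward: the C10 chain carrying the silyl peroxyketal is built (steps 1–4), the alkene is made as a chiral ester (step 5), the only ring closes in the [3+2] annulation (step 6), and the triene is added afterwards by two olefinations (steps 10 and 13).
- Stereochemistry: C3 and C5 both arise in step 6, with trans expected only as a modest preference of the ring closure. The absolute configuration is not induced; the (R)-pantolactone ester makes the mirror-image ring forms diastereomers, and (3R,5S) is isolated by chromatography. 7E comes from a stabilised ylide, 9E from the Julia–Kocienski step, 12Z from (Z)-hex-3-en-1-ol.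

Key step: step 6

Remark (assumptions): 6-bromohexan-1-ol, CH2=C(CH3)CH2MgCl solution, 3-methylbut-3-enoic acid, (R)-pantolactone and (Z)-hex-3-en-1-ol are bought. The configuration of the isolated diastereomer 12 must be proven (crystal structure of 12 or of a crystalline ester of 14, or correlation through the rotation of 20) before it is carried on. Side-chain carbons are numbered from the ring outward.

**Step 1**
Reactants: 1 6-bromohexan-1-ol
Product: 2 [(6-bromohexyl)oxy](tert-butyl)diphenylsilane
Conditions: TBDPSCl, imidazole, CH2Cl2, 0 °C → rt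
Reagents that add atoms: tert-butyl(chloro)diphenylsilane, CC(C)(C)[Si](Cl)(c1ccccc1)c1ccccc1
Why: Imidazole-promoted silyl ether formation on the primary alcohol gives a group that should withstand the Grignard reagent, ozone and SnCl4 used later.

**Step 2**
Reactants: 2 [(6-bromohexyl)oxy](tert-butyl)diphenylsilane
Product: 3 tert-butyl[(8-methylnon-8-en-1-yl)oxy]diphenylsilane
Conditions: CH2=C(CH3)CH2MgCl (1.5 equiv), Li2CuCl4 (3 mol%), THF, −20 °C → rt
Reagents that add atoms: 2-methylallylmagnesium chloride, CC(=C)C[Mg]Cl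
Why: Copper-catalysed cross-coupling of a primary alkyl bromide with an allylic Grignard reagent joins the methallyl unit, whose two termini are equivalent, and leaves the silyl ether alone.

**Step 3**
Reactants: 3 tert-butyl[(8-methylnon-8-en-1-yl)oxy]diphenylsilane
Product: 5 tert-butyl[(8-hydroperoxy-8-methoxynonyl)oxy]diphenylsilane, via carbonyl oxide 4 (not isolated)
Conditions: O3, CH2Cl2/MeOH (4:1), −78 °C to a faint blue end point; N2 purge; cold concentration, chromatography
Reagents that add atoms: ozone, [O-][O+]=O; methanol, CO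
Why: In this Criegee ozonolysis the primary ozonide of a 1,1-disubstituted alkene should fragment to the more substituted carbonyl oxide 4 and formaldehyde, and methanol traps 4 as the α-methoxy hydroperoxide; its ketal carbon is racemic, which does not matter because it becomes planar in step 6.

**Step 4**
Reactants: 5 tert-butyl[(8-hydroperoxy-8-methoxynonyl)oxy]diphenylsilane
Product: 6 tert-butyl({8-methoxy-8-[(triethylsilyl)peroxy]nonyl}oxy)diphenylsilane
Conditions: Et3SiCl, imidazole, DMF, 0 °C
Reagents that add atoms: chlorotriethylsilane, CC[Si](Cl)(CC)CC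
Why: O-Silylation of the hydroperoxide, which is more acidic than an alcohol, under mild base should give the silyl peroxyketal without ionising the ketal.

**Step 5**
Reactants: 7 3-methylbut-3-enoic acid; 8 (R)-pantolactone [(3R)-3-hydroxy-4,4-dimethyloxolan-2-one]
Product: 9 (3R)-4,4-dimethyl-2-oxooxolan-3-yl 3-methylbut-3-enoate
Conditions: DCC, DMAP (5 mol%), CH2Cl2, −10 → 0 °C
Reagents that add atoms: none
Why: Steglich esterification at low temperature with little DMAP should acylate the hindered alcohol without moving the β,γ-double bond into conjugation, and the stereocentre of 8 is not involved.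

**Step 6**
Reactants: 6 tert-butyl({8-methoxy-8-[(triethylsilyl)peroxy]nonyl}oxy)diphenylsilane; 9 (3R)-4,4-dimethyl-2-oxooxolan-3-yl 3-methylbut-3-enoate
Product: 12 (3R)-4,4-dimethyl-2-oxooxolan-3-yl 2-[(3R,5S)-5-{7-[(tert-butyldiphenylsilyl)oxy]heptyl}-3,5-dimethyl-1,2-dioxolan-3-yl]acetate, via silylperoxycarbenium ion 10 (not isolated), via tertiary carbocation 11 (not isolated)
Conditions: SnCl4 (1.0 equiv), 9 (2 equiv), CH2Cl2, −78 °C; aq. NaHCO3; chromatography on silica, then normal-phase HPLC
Reagents that add atoms: none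
Why: SnCl4 takes methoxide from 6 to give ion 10, the CH2 terminus of the alkene of 9 adds to its carbon (bond C4–C5) to give cation 11, and the silylated peroxide oxygen captures C3 (bond O2–C3) while the triethylsilyl group leaves with the methoxide as methoxytriethylsilane, which sets the Lewis acid free again. The closest known reaction type is the Lewis acid-mediated [3+2] annulation of triethylsilyl peroxyketals with alkenes to 1,2-dioxolanes, applied here to a β,γ-unsaturated ester. The one ring, the 1,2-dioxolane, closes by combination of a carbenium ion with the distal peroxide oxygen, a five-membered closure that counts as 5-endo with respect to the cationic carbon and carries no stereoelectronic penalty because the acceptor is an empty p orbital. C5 forms on a planar ion whose faces differ only by methyl against a primary alkyl chain and is therefore not controlled; C3 is set relative to C5 in the ring closure, where an envelope transition state with the heptyl chain and the CH2CO2R arm on opposite faces should be slightly preferred (trans). The (R)-pantolactone unit is too remote to steer either centre but turns the two mirror-image trans arrangements into diastereomers, so the (3R,5S) isomer 12 is separated by chromatography from the other three ring stereoisomers. The step needs Markovnikov addition and ring closure faster than proton loss next to the ester, which the 1,1-disubstituted alkene (tertiary cation, quaternary C3), the ketone-derived ion (quaternary C5), the low temperature and the intramolecular oxygen nucleophile should secure.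

**Step 7**
Reactants: 12 (3R)-4,4-dimethyl-2-oxooxolan-3-yl 2-[(3R,5S)-5-{7-[(tert-butyldiphenylsilyl)oxy]heptyl}-3,5-dimethyl-1,2-dioxolan-3-yl]acetate
Product: 13 methyl 2-[(3R,5S)-5-{7-[(tert-butyldiphenylsilyl)oxy]heptyl}-3,5-dimethyl-1,2-dioxolan-3-yl]acetate
Conditions: K2CO3 (0.2 equiv), MeOH, 0 °C → rt
Reagents that add atoms: methanol, CO
Why: Carbonate-catalysed transesterification of the activated α-acyloxy-lactone ester should free the auxiliary under conditions too mild to enolise the ester or cleave the silyl ether, and the peroxide carbons carry no hydrogen, so C3 and C5 stay as set.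

**Step 8**
Reactants: 13 methyl 2-[(3R,5S)-5-{7-[(tert-butyldiphenylsilyl)oxy]heptyl}-3,5-dimethyl-1,2-dioxolan-3-yl]acetate
Product: 14 methyl 2-[(3R,5S)-5-(7-hydroxyheptyl)-3,5-dimethyl-1,2-dioxolan-3-yl]acetate
Conditions: Bu4NF, AcOH (1:1), THF, 0 °C → rt
Reagents that add atoms: none
Why: Fluoride-induced cleavage of the silyl ether, buffered with acetic acid, avoids basic species that could enolise the ester next to the β-peroxy carbon.

**Step 9**
Reactants: 14 methyl 2-[(3R,5S)-5-(7-hydroxyheptyl)-3,5-dimethyl-1,2-dioxolan-3-yl]acetate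
Product: 15 methyl 2-[(3R,5S)-3,5-dimethyl-5-(7-oxoheptyl)-1,2-dioxolan-3-yl]acetate
Conditions: Dess–Martin periodinane, CH2Cl2, 0 °C → rt
Reagents that add atoms: none
Why: Dess–Martin oxidation should take the primary alcohol to the aldehyde under neutral, non-reducing conditions that leave the O–O bond and the ester intact.

**Step 10**
Reactants: 15 methyl 2-[(3R,5S)-3,5-dimethyl-5-(7-oxoheptyl)-1,2-dioxolan-3-yl]acetate
Product: 16 methyl 2-[(3R,5S)-3,5-dimethyl-5-[(7E)-9-oxonon-7-en-1-yl]-1,2-dioxolan-3-yl]acetate
Conditions: Ph3P=CHCHO (1.3 equiv), toluene, 80 °C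
Reagents that add atoms: (triphenylphosphoranylidene)acetaldehyde, O=CC=P(c1ccccc1)(c1ccccc1)c1ccccc1
Why: The Wittig reaction of a stabilised formyl ylide should give the (E)-enal, and such ylides do not reduce a hindered dialkyl peroxide.

**Step 11**
Reactants: 17 (Z)-hex-3-en-1-ol
Product: 18 5-{[(3Z)-hex-3-en-1-yl]sulfanyl}-1-phenyl-1H-tetrazole
Conditions: 1-phenyl-1H-tetrazole-5-thiol, PPh3, DIAD, THF, 0 °C → rt
Reagents that add atoms: 1-phenyl-1H-tetrazole-5-thiol, Sc1nnnn1-c1ccccc1
Why: Mitsunobu thioetherification of a primary alcohol with the acidic heteroaryl thiol does not touch the Z-alkene.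

**Step 12**
Reactants: 18 5-{[(3Z)-hex-3-en-1-yl]sulfanyl}-1-phenyl-1H-tetrazole
Product: 19 5-{[(3Z)-hex-3-en-1-yl]sulfonyl}-1-phenyl-1H-tetrazole
Conditions: (NH4)6Mo7O24·4H2O (10 mol%), 30% aq. H2O2, EtOH, 0 °C → rt
Reagents that add atoms: hydrogen peroxide, OO
Why: Molybdate-catalysed sulfide-to-sulfone oxidation with hydrogen peroxide is selective for sulfur over an isolated alkene.

**Step 13**
Reactants: 16 methyl 2-[(3R,5S)-3,5-dimethyl-5-[(7E)-9-oxonon-7-en-1-yl]-1,2-dioxolan-3-yl]acetate; 19 5-{[(3Z)-hex-3-en-1-yl]sulfonyl}-1-phenyl-1H-tetrazole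
Product: 20 methyl 2-[(3R,5S)-3,5-dimethyl-5-[(7E,9E,12Z)-pentadeca-7,9,12-trien-1-yl]-1,2-dioxolan-3-yl]acetate
Conditions: 19 (1.3 equiv), KN(SiMe3)2 (1.2 equiv), DME, −78 °C, 30 min; then 16, −78 °C → rt
Reagents that add atoms: none
Why: In this Julia–Kocienski olefination the pre-formed potassium salt of 19 adds to the enal, and Smiles rearrangement with loss of SO2 and the tetrazololate should give the 9E bond, while 7E and 12Z are carried in unchanged and keeping the base below the amount of sulfone protects the β-peroxy ester from enolisation.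

**Compound list**
1 | 6-bromohexan-1-ol | OCCCCCCBr | starting material
2 | [(6-bromohexyl)oxy](tert-butyl)diphenylsilane | BrCCCCCCO[Si](c1ccccc1)(c1ccccc1)C(C)(C)C | intermediate
3 | tert-butyl[(8-methylnon-8-en-1-yl)oxy]diphenylsilane | C=C(C)CCCCCCCO[Si](c1ccccc1)(c1ccccc1)C(C)(C)C | intermediate
4 | carbonyl oxide of 9-[(tert-butyldiphenylsilyl)oxy]nonan-2-one (not isolated) | CC(=[O+][O-])CCCCCCCO[Si](c1ccccc1)(c1ccccc1)C(C)(C)C | intermediate
5 | tert-butyl[(8-hydroperoxy-8-methoxynonyl)oxy]diphenylsilane (racemic at the ketal carbon) | CC(OC)(OO)CCCCCCCO[Si](c1ccccc1)(c1ccccc1)C(C)(C)C | intermediate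
6 | tert-butyl({8-methoxy-8-[(triethylsilyl)peroxy]nonyl}oxy)diphenylsilane (racemic at the ketal carbon) | CC(OC)(OO[Si](CC)(CC)CC)CCCCCCCO[Si](c1ccccc1)(c1ccccc1)C(C)(C)C | intermediate
7 | 3-methylbut-3-enoic acid | C=C(C)CC(=O)O | starting material
8 | (R)-pantolactone, (3R)-3-hydroxy-4,4-dimethyloxolan-2-one | CC1(C)COC(=O)[C@@H]1O | starting material
9 | (3R)-4,4-dimethyl-2-oxooxolan-3-yl 3-methylbut-3-enoate | C=C(C)CC(=O)O[C@H]1C(=O)OCC1(C)C | intermediate
10 | silylperoxycarbenium ion, 9-[(tert-butyldiphenylsilyl)oxy]-2-[(triethylsilyl)peroxy]nonan-2-ylium (not isolated) | CC(=[O+]O[Si](CC)(CC)CC)CCCCCCCO[Si](c1ccccc1)(c1ccccc1)C(C)(C)C | intermediate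
11 | tertiary carbocation at C3 after C4–C5 bond formation, 5S epimer shown (not isolated) | CC(C)(C)[Si](c1ccccc1)(c1ccccc1)OCCCCCCC[C@@](OO[Si](CC)(CC)CC)(C)C[C+](C)CC(=O)O[C@H]2C(=O)OCC2(C)C | intermediate
12 | (3R)-4,4-dimethyl-2-oxooxolan-3-yl 2-[(3R,5S)-5-{7-[(tert-butyldiphenylsilyl)oxy]heptyl}-3,5-dimethyl-1,2-dioxolan-3-yl]acetate | CC(C)(C)[Si](c1ccccc1)(c1ccccc1)OCCCCCCC[C@@]2(C)C[C@](C)(CC(=O)O[C@H]3C(=O)OCC3(C)C)OO2 | intermediate
13 | methyl 2-[(3R,5S)-5-{7-[(tert-butyldiphenylsilyl)oxy]heptyl}-3,5-dimethyl-1,2-dioxolan-3-yl]acetate | CC(C)(C)[Si](c1ccccc1)(c1ccccc1)OCCCCCCC[C@@]2(C)C[C@](C)(CC(=O)OC)OO2 | intermediate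
14 | methyl 2-[(3R,5S)-5-(7-hydroxyheptyl)-3,5-dimethyl-1,2-dioxolan-3-yl]acetate | OCCCCCCC[C@@]1(C)C[C@](C)(CC(=O)OC)OO1 | intermediate
15 | methyl 2-[(3R,5S)-3,5-dimethyl-5-(7-oxoheptyl)-1,2-dioxolan-3-yl]acetate | O=CCCCCCC[C@@]1(C)C[C@](C)(CC(=O)OC)OO1 | intermediate
16 | methyl 2-[(3R,5S)-3,5-dimethyl-5-[(7E)-9-oxonon-7-en-1-yl]-1,2-dioxolan-3-yl]acetate | O=C/C=C/CCCCCC[C@@]1(C)C[C@](C)(CC(=O)OC)OO1 | intermediate
17 | (Z)-hex-3-en-1-ol | CC/C=C\CCO | starting material
18 | 5-{[(3Z)-hex-3-en-1-yl]sulfanyl}-1-phenyl-1H-tetrazole | CC/C=C\CCSc1nnnn1-c1ccccc1 | intermediate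
19 | 5-{[(3Z)-hex-3-en-1-yl]sulfonyl}-1-phenyl-1H-tetrazole | CC/C=C\CCS(=O)(=O)c1nnnn1-c1ccccc1 | intermediate
20 | methyl 2-[(3R,5S)-3,5-dimethyl-5-[(7E,9E,12Z)-pentadeca-7,9,12-trien-1-yl]-1,2-dioxolan-3-yl]acetate | CC/C=C\C/C=C/C=C/CCCCCC[C@@]1(C)C[C@](C)(CC(=O)OC)OO1 | target

**Count**
Total steps: 13. Longest linear sequence: 10 (steps 1–4, 6–10, 13).

**Steps most likely to fail**

1. Step 6. Three things may go wrong: the tertiary cation may lose a proton next to the ester before the peroxide oxygen closes the ring; the ring closure may show little preference for trans; and the four ester diastereomers may not separate cleanly. The fallback sets out from 6 and comes back at 13; it forms the two bonds in separate operations and makes the elimination product the intended intermediate. Methyl 3-methylbut-2-enoate is converted with LiN(iPr)2 and Me3SiCl (THF, −78 °C) into the silyl dienolate 1-methoxy-3-methyl-1-(trimethylsilyloxy)buta-1,3-diene F1. Ion 10, generated from 6 with SnCl4 in CH2Cl2 at −78 °C, is attacked by the terminal CH2 of F1 in a vinylogous Mukaiyama-type addition, which forms the same C4–C5 bond and should give racemic methyl (2E)-12-[(tert-butyldiphenylsilyl)oxy]-3,5-dimethyl-5-[(triethylsilyl)peroxy]dodec-2-enoate F2. HF·pyridine in THF at 0 °C should remove only the peroxide-bound silyl group to give methyl (2E)-12-[(tert-butyldiphenylsilyl)oxy]-5-hydroperoxy-3,5-dimethyldodec-2-enoate F3. Et2NH in CF3CH2OH then closes O2–C3 by 5-exo-trig peroxy-Michael addition. The trans pair is separated from the cis pair on silica, and 13 from its enantiomer by preparative HPLC on a cellulose tris(3,5-dimethylphenylcarbamate) phase. Steps 5 and 7 are then not needed.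

2. Step 13. The addition–rearrangement sequence may show poor E selectivity with a conjugated aldehyde, and any free base may enolise the ester and expel the peroxide oxygen by E1cB ring opening, which would destroy the ring or scramble C3. The fallback sets out from 15 and comes back at 20, replacing steps 10 to 13 with a cross-coupling in which both diene bonds come from syn additions to terminal alkynes. Seyferth–Gilbert homologation of 15 with dimethyl (1-diazo-2-oxopropyl)phosphonate (K2CO3, MeOH) should give methyl 2-[(3R,5S)-3,5-dimethyl-5-(oct-7-yn-1-yl)-1,2-dioxolan-3-yl]acetate F4. Hydroboration with pinacolborane (Cp2Zr(H)Cl and Et3N, catalytic, CH2Cl2) should give methyl 2-[(3R,5S)-3,5-dimethyl-5-[(7E)-8-(4,4,5,5-tetramethyl-1,3,2-dioxaborolan-2-yl)oct-7-en-1-yl]-1,2-dioxolan-3-yl]acetate F5. Separately, bought (Z)-1-bromopent-2-ene and HC≡CMgBr (CuBr·SMe2 catalytic, THF) give (4Z)-hept-4-en-1-yne F6, and Cp2Zr(H)Cl followed by I2 gives (1E,4Z)-1-iodohepta-1,4-diene F7. Suzuki–Miyaura coupling of F5 with F7 (PdCl2(dppf), K3PO4, THF/H2O, rt) joins C8 to C9 and gives 20.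

3. Step 10. The enal formed may itself react with the ylide (second homologation to the dienal), and the slow reaction means long heating of a peroxide. The fallback sets out from 15 and comes back at 16. Wittig methylenation (Ph3PCH3Br, KOtBu, THF, −78 → 0 °C, ylide formed before the aldehyde is added) should give methyl 2-[(3R,5S)-3,5-dimethyl-5-(oct-7-en-1-yl)-1,2-dioxolan-3-yl]acetate F8. Cross-metathesis of F8 with excess crotonaldehyde (second-generation Hoveyda–Grubbs catalyst, CH2Cl2, 40 °C) should give the (E)-enal 16 with loss of propene; the electron-poor enal does not react further.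

**Further compounds**
F1 | step 6 | 1-methoxy-3-methyl-1-(trimethylsilyloxy)buta-1,3-diene | C=C(C)C=C(OC)O[Si](C)(C)C
F2 | step 6 | methyl (2E)-12-[(tert-butyldiphenylsilyl)oxy]-3,5-dimethyl-5-[(triethylsilyl)peroxy]dodec-2-enoate (racemic) | CC[Si](CC)(CC)OOC(C)(C/C(C)=C/C(=O)OC)CCCCCCCO[Si](c1ccccc1)(c1ccccc1)C(C)(C)C
F3 | step 6 | methyl (2E)-12-[(tert-butyldiphenylsilyl)oxy]-5-hydroperoxy-3,5-dimethyldodec-2-enoate (racemic) | OOC(C)(C/C(C)=C/C(=O)OC)CCCCCCCO[Si](c1ccccc1)(c1ccccc1)C(C)(C)C
F4 | step 13 | methyl 2-[(3R,5S)-3,5-dimethyl-5-(oct-7-yn-1-yl)-1,2-dioxolan-3-yl]acetate | C#CCCCCCC[C@@]1(C)C[C@](C)(CC(=O)OC)OO1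
F5 | step 13 | methyl 2-[(3R,5S)-3,5-dimethyl-5-[(7E)-8-(4,4,5,5-tetramethyl-1,3,2-dioxaborolan-2-yl)oct-7-en-1-yl]-1,2-dioxolan-3-yl]acetate | CC1(C)OB(/C=C/CCCCCC[C@@]2(C)C[C@](C)(CC(=O)OC)OO2)OC1(C)C
F6 | step 13 | (4Z)-hept-4-en-1-yne | C#CC/C=C\CC
F7 | step 13 | (1E,4Z)-1-iodohepta-1,4-diene | I/C=C/C/C=C\CC
F8 | step 10 | methyl 2-[(3R,5S)-3,5-dimethyl-5-(oct-7-en-1-yl)-1,2-dioxolan-3-yl]acetate | C=CCCCCCC[C@@]1(C)C[C@](C)(CC(=O)OC)OO1
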